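**Plan**

Locants follow 2-oxaspiro[4.5]deca-6,9-dien-8-one: C1 carries the side chain C1'–C2', C3 the aryl group, C4 the CH2OH group, C5 is the spiro carbon, C7 carries OMe.
Retrosynthesis: cut C6=C7 (olefination) and C7–C8 (acylation), so that C7–OMe comes from a phosphonate and the dienone ring becomes a δ-lactone acylal; then cut the lactone C–O bond and C9=C10; then O2–C3, C1–C1' and C4–C5.
Forward: C5 (with two identical CH2O arms) and C4 by Ireland–Claisen rearrangement; side chain by Evans glycolate aldol; oxolane ring A by quinone methide etherification; the arms become two formyl groups and lactol ring B takes one of them; pyranone ring C; dienone ring last.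
Stereochemistry: C4 from CBS reduction and 1,3-chirality transfer; C1 and C1' from the (R)-oxazolidinone syn-aldol; C3 trans to C4 in the ring A closure; C5 is not set by a selective reaction but is read off from C4 when ring B forms.
Enabling feature: the CH2OH on C4 is cis to C6, the ring carbon next to C7–OMe, so C6 can be held as a cis-fused five-membered lactol; C8, C9 and C10 then close a 5,6-dihydro-2H-pyran-2-one whose ring oxygen sits where C7 must go.

Key step: step 19

Assumption: diethyl (methoxymethyl)phosphonate 33 and the chloroacetyl oxazolidinone 16 are taken as purchased reagents.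

Step 1
Reactants: 1 2,2-dimethyl-1,3-dioxan-5-one; 2 1-(triphenylphosphoranylidene)propan-2-one
Product: 3 1-(2,2-dimethyl-1,3-dioxan-5-ylidene)propan-2-one
Conditions: toluene, 80 °C
Reagents that add atoms: none
Why: Wittig olefination of the activated α,α'-dioxygenated ketone with a stabilised ylide should proceed under neutral conditions, and no stereo element arises because the ring carbon carries two identical CH2O arms.

Step 2
Reactants: 3 1-(2,2-dimethyl-1,3-dioxan-5-ylidene)propan-2-one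
Product: 4 (2S)-1-(2,2-dimethyl-1,3-dioxan-5-ylidene)propan-2-ol
Conditions: (R)-Me-CBS oxazaborolidine (0.1 equiv), BH3·SMe2, THF, −30 °C
Reagents that add atoms: none
Why: Corey–Bakshi–Shibata reduction, in which the alkenyl group acts as the large substituent, should give the (S)-carbinol from the (R)-catalyst.

Step 3
Reactants: 5 3-(4-hydroxy-3-methoxyphenyl)propanoic acid
Product: 7 3-[3-methoxy-4-(triisopropylsilyloxy)phenyl]propanoic acid, via bis-silyl compound 6 (not isolated)
Conditions: TIPSCl (2.2 equiv), imidazole, DMF, rt; then AcOH–THF–H2O, rt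
Reagents that add atoms: triisopropylsilyl chloride CC(C)[Si](Cl)(C(C)C)C(C)C
Why: Silylation of both acidic hydroxyl groups followed by selective hydrolysis of the labile silyl ester should leave the aryl silyl ether, a standard masking of a phenolic acid.

Step 4
Reactants: 4 (2S)-1-(2,2-dimethyl-1,3-dioxan-5-ylidene)propan-2-ol; 7 3-[3-methoxy-4-(triisopropylsilyloxy)phenyl]propanoic acid
Product: 8 (2S)-1-(2,2-dimethyl-1,3-dioxan-5-ylidene)propan-2-yl 3-[3-methoxy-4-(triisopropylsilyloxy)phenyl]propanoate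
Conditions: DCC, DMAP (cat.), CH2Cl2, 0 °C to rt
Reagents that add atoms: none
Why: Steglich esterification should acylate the secondary allylic alcohol without touching its stereocentre.

Step 5
Reactants: 8 allylic ester
Product: 11 (2R)-2-{2,2-dimethyl-5-[(E)-prop-1-enyl]-1,3-dioxan-5-yl}-3-[3-methoxy-4-(triisopropylsilyloxy)phenyl]propan-1-ol, via silyl ketene acetal 9 (not isolated), via trimethylsilyl ester 10 (not isolated)
Conditions: LiN(iPr)2 (LDA), THF, −78 °C; TMSCl, Et3N; −78 to 60 °C; then LiAlH4, 0 °C to rt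
Reagents that add atoms: none
Why: Ireland–Claisen rearrangement through a chair transition state with the carbinol methyl group equatorial should form the C4–C5 bond and the quaternary carbon, the (E)-silyl ketene acetal from LDA in THF together with the (S)-carbinol should transfer chirality to give (R) at the new centre (the future C4), and the silyl ester is reduced in the same flask by LiAlH4.

Step 6
Reactants: 11 primary alcohol
Product: 12 5-{(2R)-1-(benzyloxy)-3-[3-methoxy-4-(triisopropylsilyloxy)phenyl]propan-2-yl}-2,2-dimethyl-5-[(E)-prop-1-enyl]-1,3-dioxane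
Conditions: NaH, BnBr, Bu4NI (cat.), THF–DMF, 0 °C to rt
Reagents that add atoms: benzyl bromide BrCc1ccccc1
Why: Williamson etherification masks the future hydroxymethyl oxygen as a benzyl ether that should survive every step up to step 17.

Step 7
Reactants: 12 benzyl ether
Product: 14 5-{(2R)-1-(benzyloxy)-3-[3-methoxy-4-(triisopropylsilyloxy)phenyl]propan-2-yl}-2,2-dimethyl-1,3-dioxane-5-carbaldehyde, via secondary ozonide 13 (not isolated)
Conditions: O3, CH2Cl2, −78 °C; then PPh3, −78 °C to rt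
Reagents that add atoms: ozone [O-][O+]=O
Why: Ozonolysis cleaves the only alkene to unveil the neopentyl aldehyde (future C1), which has no α-hydrogen and cannot epimerise.

Step 8
Reactants: 15 4-(3-hydroxypropyl)-2-methoxyphenol; 16 (4R)-4-benzyl-3-(2-chloroacetyl)-1,3-oxazolidin-2-one
Product: 17 (4R)-4-benzyl-3-{2-[4-(3-hydroxypropyl)-2-methoxyphenoxy]acetyl}-1,3-oxazolidin-2-one
Conditions: K2CO3, NaI (cat.), acetone, 40 °C
Reagents that add atoms: none
Why: Williamson O-alkylation of the phenoxide (SN2 at the activated α-chloro imide) should be chemoselective because carbonate does not deprotonate the aliphatic alcohol.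

Step 9
Reactants: 17 aryloxyacetyl imide
Product: 18 (4R)-4-benzyl-3-(2-{2-methoxy-4-[3-(triisopropylsilyloxy)propyl]phenoxy}acetyl)-1,3-oxazolidin-2-one
Conditions: TIPSCl, imidazole, DMF, rt
Reagents that add atoms: triisopropylsilyl chloride CC(C)[Si](Cl)(C(C)C)C(C)C
Why: Standard silylation of the primary alcohol.

Step 10
Reactants: 18 silylated aryloxyacetyl imide; 14 neopentyl aldehyde
Product: 20 (4R)-4-benzyl-3-[(2R,3S)-3-hydroxy-2-aryloxy-3-(dioxanyl)propanoyl]-1,3-oxazolidin-2-one (syn-aldol adduct; full name in the list), via boron enolate 19 (not isolated)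
Conditions: Bu2BOTf, Et3N, CH2Cl2, −78 to 0 °C; 14, −78 to 0 °C; then H2O2, MeOH, pH 7 buffer
Reagents that add atoms: none
Why: Evans syn-aldol reaction, in which the (Z)-boron enolate reacts through a Zimmerman–Traxler transition state on the face dictated by the (R)-4-benzyl auxiliary, should set C1 (S) and C1' (R at this stage) in the syn relation of the target regardless of the remote centre of 14.

Step 11
Reactants: 20 syn-aldol adduct
Product: 21 phenol (aryl silyl ether of 20 cleaved)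
Conditions: Bu4NF (1.05 equiv), AcOH, THF, 0 °C
Reagents that add atoms: none
Why: Fluoride cleaves an aryl silyl ether far faster than a primary alkyl silyl ether, so one buffered equivalent should free only the phenol.

Step 12
Reactants: 21 phenol
Product: 23 (4R)-4-benzyl-3-[(2R)-2-aryloxy-2-{(1S,3S,4R)-4-(benzyloxymethyl)-3-(4-hydroxy-3-methoxyphenyl)-8,8-dimethyl-2,7,9-trioxaspiro[4.5]decan-1-yl}acetyl]-1,3-oxazolidin-2-one, via quinone methide 22 (not isolated)
Conditions: Ag2O, CH2Cl2, rt, dark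
Reagents that add atoms: none
Why: Oxidation of the 4-alkyl-2-methoxyphenol to the p-quinone methide and 5-exo-trig 1,6-addition of the C1 hydroxyl (the biomimetic oxolane closure of lignans) should close ring A with the aryl group trans to the C4 substituent, the less hindered and more stable arrangement.

Step 13
Reactants: 23 oxolane imide
Product: 24 (2S)-2-aryloxy-2-{(1S,3S,4R)-4-(benzyloxymethyl)-3-(4-hydroxy-3-methoxyphenyl)-8,8-dimethyl-2,7,9-trioxaspiro[4.5]decan-1-yl}ethanol
Conditions: LiBH4, MeOH (1 equiv), THF, 0 °C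
Reagents that add atoms: none
Why: Reductive cleavage of the Evans imide with LiBH4 gives the primary alcohol C2' and returns the auxiliary, and no other group is reducible.

Step 14
Reactants: 24 phenol alcohol
Product: 25 bis(triisopropylsilyl) ether of 24
Conditions: TIPSOTf, 2,6-lutidine, CH2Cl2, 0 °C
Reagents that add atoms: triisopropylsilyl trifluoromethanesulfonate CC(C)[Si](OS(=O)(=O)C(F)(F)F)(C(C)C)C(C)C
Why: Silyl triflate with 2,6-lutidine silylates the phenol and the primary alcohol, so that no free hydroxyl remains for the oxidation and acylation steps that follow.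

Step 15
Reactants: 25 spiro acetonide
Product: 26 oxolane-3,3-diyldimethanol (neopentyl 1,3-diol)
Conditions: AcOH–H2O–THF (3:1:1), 45 °C
Reagents that add atoms: none
Why: Acid hydrolysis of the 1,3-dioxane acetal should free the neopentyl 1,3-diol while triisopropylsilyl and benzyl ethers persist.

Step 16
Reactants: 26 neopentyl 1,3-diol
Product: 27 oxolane-3,3-dicarbaldehyde
Conditions: (COCl)2, DMSO, CH2Cl2, −78 °C; Et3N, −78 to 0 °C
Reagents that add atoms: none
Why: Swern oxidation converts both primary alcohols into a non-enolisable 2,2-disubstituted malonaldehyde.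

Step 17
Reactants: 27 dialdehyde
Product: 29 (1R,2S,4S,5R)-6-hydroxy-3,7-dioxabicyclo[3.3.0]octane-5-carbaldehyde (lactol aldehyde; full name in the list), via hydroxy dialdehyde 28 (not isolated)
Conditions: H2 (1 atm), Pd/C, EtOAc, rt
Reagents that add atoms: none
Why: Hydrogenolysis of the benzyl ether frees the C4 hydroxymethyl group, which should close only onto the formyl group cis to it because the resulting 3,7-dioxabicyclo[3.3.0]octane must be cis-fused; this differentiates the two formyl groups and thereby fixes the configuration of the quaternary carbon (future C5).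

Step 18
Reactants: 29 lactol aldehyde; 30 (triphenylphosphoranylidene)ethenone
Product: 32 tricyclic δ-lactone acylal, via ester ylide 31 (not isolated)
Conditions: toluene, 80 °C
Reagents that add atoms: none
Why: Bestmann ylide cascade, in which the lactol hydroxyl adds to the ketene to give an ester ylide that undergoes intramolecular Wittig olefination with the remaining aldehyde, should give the six-membered lactone that enforces the cis C9=C10 bond; the acetal centre may form as either epimer since it is destroyed in step 19.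

Step 19
Reactants: 32 tricyclic δ-lactone acylal; 33 diethyl (methoxymethyl)phosphonate
Product: 35 tris(triisopropylsilyl) ether of the target, via ketophosphonate lactol 34 (not isolated)
Conditions: 33 (2.2 equiv), LiN(iPr)2 (LDA), THF, −78 °C; then 32, −78 °C to rt
Reagents that add atoms: none
Why: Proposed new method: the lithiated α-methoxyphosphonate adds 1,2 to the lactone carbonyl C8, the tetrahedral alkoxide expels the hemiacetal oxygen on C6, the lactolate so formed is in equilibrium with the free C6 aldehyde (opening the temporary ring B and releasing the C4 hydroxymethyl group), and the β-ketophosphonate carbanion at C7 closes the ring by intramolecular Horner–Wadsworth–Emmons olefination to form C6=C7, so that the ring oxygen of a 5,6-dihydro-2H-pyran-2-one is exchanged for the methoxy-bearing carbon in one flask. The closest known reaction types are the acylation of lithiated phosphonates by lactones followed by intramolecular olefination (lactone to carbocyclic enone) and the one-flask conversion of enol lactones into cyclohexenones with a methylphosphonate anion; new here are the acylal lactone, which frees an aldehyde instead of a ketone, and the α-methoxy group on the phosphonate. The six-membered carbocycle closes in the 6-(enolexo)-exo-trig mode by attack of C7 on the aldehyde carbon C6, and the cis geometry of C9=C10 that this closure needs is inherited from the lactone ring. No new stereocentre is formed: the acetal centre C6 becomes trigonal and the spiro centre C5 keeps the configuration fixed by the cis-fused lactol of step 17, which is why the methoxy group ends on the arm cis to the hydroxymethyl group. The step needs 1,2- over 1,4-addition, a single acylation and retention of the (Z)-enone; the neopentyl position of C10 disfavours conjugate addition, the β-ketophosphonate is protected from a second addition as its enolate, and C9=C10 is only cross-conjugated to the carbanion and so cannot isomerise through it.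

Step 20
Reactants: 35 tris(triisopropylsilyl) ether of the target
Product: 36 (1S,3S,4R,5S)-3-(4-hydroxy-3-methoxyphenyl)-4-(hydroxymethyl)-1-{(1S)-2-hydroxy-1-[4-(3-hydroxypropyl)-2-methoxyphenoxy]ethyl}-7-methoxy-2-oxaspiro[4.5]deca-6,9-dien-8-one (CNP0252711.1)
Conditions: HF·pyridine, pyridine, THF, 0 °C to rt
Reagents that add atoms: none
Why: Fluoride cleaves the three silyl ethers, and buffering with pyridine should protect the dienone and the benzylic ether.

**Compound list**

1 | 2,2-dimethyl-1,3-dioxan-5-one | CC1(C)OCC(=O)CO1 | starting material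
2 | 1-(triphenylphosphoranylidene)propan-2-one | CC(=O)C=P(c1ccccc1)(c1ccccc1)c1ccccc1 | starting material
3 | 1-(2,2-dimethyl-1,3-dioxan-5-ylidene)propan-2-one | CC(=O)C=C1COC(C)(C)OC1 | intermediate
4 | (2S)-1-(2,2-dimethyl-1,3-dioxan-5-ylidene)propan-2-ol | C[C@H](O)C=C1COC(C)(C)OC1 | intermediate
5 | 3-(4-hydroxy-3-methoxyphenyl)propanoic acid (dihydroferulic acid) | COc1cc(CCC(=O)O)ccc1O | starting material
6 | triisopropylsilyl 3-[3-methoxy-4-(triisopropylsilyloxy)phenyl]propanoate | COc1cc(CCC(=O)O[Si](C(C)C)(C(C)C)C(C)C)ccc1O[Si](C(C)C)(C(C)C)C(C)C | intermediate (not isolated)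
7 | 3-[3-methoxy-4-(triisopropylsilyloxy)phenyl]propanoic acid | COc1cc(CCC(=O)O)ccc1O[Si](C(C)C)(C(C)C)C(C)C | intermediate
8 | (2S)-1-(2,2-dimethyl-1,3-dioxan-5-ylidene)propan-2-yl 3-[3-methoxy-4-(triisopropylsilyloxy)phenyl]propanoate | C[C@H](OC(=O)CCc1ccc(O[Si](C(C)C)(C(C)C)C(C)C)c(OC)c1)C=C1COC(C)(C)OC1 | intermediate
9 | (E)-trimethylsilyl ketene acetal of ester 8 (OSiMe3 trans to the benzylic CH2) | C[C@H](O/C(O[Si](C)(C)C)=C\Cc1ccc(O[Si](C(C)C)(C(C)C)C(C)C)c(OC)c1)C=C1COC(C)(C)OC1 | intermediate (not isolated)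
10 | trimethylsilyl (2R)-2-{2,2-dimethyl-5-[(E)-prop-1-enyl]-1,3-dioxan-5-yl}-3-[3-methoxy-4-(triisopropylsilyloxy)phenyl]propanoate | C[Si](C)(C)OC(=O)[C@H](Cc1ccc(O[Si](C(C)C)(C(C)C)C(C)C)c(OC)c1)C1(/C=C/C)COC(C)(C)OC1 | intermediate (not isolated)
11 | (2R)-2-{2,2-dimethyl-5-[(E)-prop-1-enyl]-1,3-dioxan-5-yl}-3-[3-methoxy-4-(triisopropylsilyloxy)phenyl]propan-1-ol | OC[C@H](Cc1ccc(O[Si](C(C)C)(C(C)C)C(C)C)c(OC)c1)C1(/C=C/C)COC(C)(C)OC1 | intermediate
12 | 5-{(2R)-1-(benzyloxy)-3-[3-methoxy-4-(triisopropylsilyloxy)phenyl]propan-2-yl}-2,2-dimethyl-5-[(E)-prop-1-enyl]-1,3-dioxane | c1ccccc1COC[C@H](Cc1ccc(O[Si](C(C)C)(C(C)C)C(C)C)c(OC)c1)C1(/C=C/C)COC(C)(C)OC1 | intermediate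
13 | 5-{(2R)-1-(benzyloxy)-3-[3-methoxy-4-(triisopropylsilyloxy)phenyl]propan-2-yl}-2,2-dimethyl-5-(5-methyl-1,2,4-trioxolan-3-yl)-1,3-dioxane (secondary ozonide, isomer mixture) | CC1OOC(O1)C1(COC(C)(C)OC1)[C@H](COCc1ccccc1)Cc1ccc(O[Si](C(C)C)(C(C)C)C(C)C)c(OC)c1 | intermediate (not isolated)
14 | 5-{(2R)-1-(benzyloxy)-3-[3-methoxy-4-(triisopropylsilyloxy)phenyl]propan-2-yl}-2,2-dimethyl-1,3-dioxane-5-carbaldehyde | O=CC1(COC(C)(C)OC1)[C@H](COCc1ccccc1)Cc1ccc(O[Si](C(C)C)(C(C)C)C(C)C)c(OC)c1 | intermediate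
15 | 4-(3-hydroxypropyl)-2-methoxyphenol (dihydroconiferyl alcohol) | COc1cc(CCCO)ccc1O | starting material
16 | (4R)-4-benzyl-3-(2-chloroacetyl)-1,3-oxazolidin-2-one | ClCC(=O)N1[C@H](Cc2ccccc2)COC1=O | starting material
17 | (4R)-4-benzyl-3-{2-[4-(3-hydroxypropyl)-2-methoxyphenoxy]acetyl}-1,3-oxazolidin-2-one | COc1cc(CCCO)ccc1OCC(=O)N1[C@H](Cc2ccccc2)COC1=O | intermediate
18 | (4R)-4-benzyl-3-(2-{2-methoxy-4-[3-(triisopropylsilyloxy)propyl]phenoxy}acetyl)-1,3-oxazolidin-2-one | COc1cc(CCCO[Si](C(C)C)(C(C)C)C(C)C)ccc1OCC(=O)N1[C@H](Cc2ccccc2)COC1=O | intermediate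
19 | dibutylboron (Z)-enolate of imide 18 | CCCCB(CCCC)O/C(=C\Oc1ccc(CCCO[Si](C(C)C)(C(C)C)C(C)C)cc1OC)N1[C@H](Cc2ccccc2)COC1=O | intermediate (not isolated)
20 | (4R)-4-benzyl-3-[(2R,3S)-3-(5-{(2R)-1-(benzyloxy)-3-[3-methoxy-4-(triisopropylsilyloxy)phenyl]propan-2-yl}-2,2-dimethyl-1,3-dioxan-5-yl)-3-hydroxy-2-{2-methoxy-4-[3-(triisopropylsilyloxy)propyl]phenoxy}propanoyl]-1,3-oxazolidin-2-one | O=C(N1[C@H](Cc2ccccc2)COC1=O)[C@H](Oc1ccc(CCCO[Si](C(C)C)(C(C)C)C(C)C)cc1OC)[C@@H](O)C1(COC(C)(C)OC1)[C@H](COCc1ccccc1)Cc1ccc(O[Si](C(C)C)(C(C)C)C(C)C)c(OC)c1 | intermediate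
21 | (4R)-4-benzyl-3-[(2R,3S)-3-{5-[(2R)-1-(benzyloxy)-3-(4-hydroxy-3-methoxyphenyl)propan-2-yl]-2,2-dimethyl-1,3-dioxan-5-yl}-3-hydroxy-2-{2-methoxy-4-[3-(triisopropylsilyloxy)propyl]phenoxy}propanoyl]-1,3-oxazolidin-2-one | O=C(N1[C@H](Cc2ccccc2)COC1=O)[C@H](Oc1ccc(CCCO[Si](C(C)C)(C(C)C)C(C)C)cc1OC)[C@@H](O)C1(COC(C)(C)OC1)[C@H](COCc1ccccc1)Cc1ccc(O)c(OC)c1 | intermediate
22 | p-quinone methide of 21 (2-methoxy-4-alkylidenecyclohexa-2,5-dien-1-one; the alkylidene carbon is the future C3) | O=C(N1[C@H](Cc2ccccc2)COC1=O)[C@H](Oc1ccc(CCCO[Si](C(C)C)(C(C)C)C(C)C)cc1OC)[C@@H](O)C1(COC(C)(C)OC1)[C@H](COCc1ccccc1)C=C1C=CC(=O)C(OC)=C1 | intermediate (not isolated)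
23 | (4R)-4-benzyl-3-[(2R)-2-{(1S,3S,4R)-4-(benzyloxymethyl)-3-(4-hydroxy-3-methoxyphenyl)-8,8-dimethyl-2,7,9-trioxaspiro[4.5]decan-1-yl}-2-{2-methoxy-4-[3-(triisopropylsilyloxy)propyl]phenoxy}acetyl]-1,3-oxazolidin-2-one | O=C(N1[C@H](Cc2ccccc2)COC1=O)[C@H](Oc1ccc(CCCO[Si](C(C)C)(C(C)C)C(C)C)cc1OC)[C@H]1O[C@H](c2ccc(O)c(OC)c2)[C@@H](COCc2ccccc2)C12COC(C)(C)OC2 | intermediate
24 | (2S)-2-{(1S,3S,4R)-4-(benzyloxymethyl)-3-(4-hydroxy-3-methoxyphenyl)-8,8-dimethyl-2,7,9-trioxaspiro[4.5]decan-1-yl}-2-{2-methoxy-4-[3-(triisopropylsilyloxy)propyl]phenoxy}ethanol | OC[C@H](Oc1ccc(CCCO[Si](C(C)C)(C(C)C)C(C)C)cc1OC)[C@H]1O[C@H](c2ccc(O)c(OC)c2)[C@@H](COCc2ccccc2)C12COC(C)(C)OC2 | intermediate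
25 | (1S,3S,4R)-4-(benzyloxymethyl)-3-[3-methoxy-4-(triisopropylsilyloxy)phenyl]-1-[(1S)-1-{2-methoxy-4-[3-(triisopropylsilyloxy)propyl]phenoxy}-2-(triisopropylsilyloxy)ethyl]-8,8-dimethyl-2,7,9-trioxaspiro[4.5]decane | CC(C)[Si](C(C)C)(C(C)C)OC[C@H](Oc1ccc(CCCO[Si](C(C)C)(C(C)C)C(C)C)cc1OC)[C@H]1O[C@H](c2ccc(O[Si](C(C)C)(C(C)C)C(C)C)c(OC)c2)[C@@H](COCc2ccccc2)C12COC(C)(C)OC2 | intermediate
26 | {(2S,4R,5S)-4-(benzyloxymethyl)-5-[3-methoxy-4-(triisopropylsilyloxy)phenyl]-2-[(1S)-1-{2-methoxy-4-[3-(triisopropylsilyloxy)propyl]phenoxy}-2-(triisopropylsilyloxy)ethyl]oxolane-3,3-diyl}dimethanol | CC(C)[Si](C(C)C)(C(C)C)OC[C@H](Oc1ccc(CCCO[Si](C(C)C)(C(C)C)C(C)C)cc1OC)[C@H]1O[C@H](c2ccc(O[Si](C(C)C)(C(C)C)C(C)C)c(OC)c2)[C@@H](COCc2ccccc2)C1(CO)CO | intermediate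
27 | (2S,4R,5S)-4-(benzyloxymethyl)-5-[3-methoxy-4-(triisopropylsilyloxy)phenyl]-2-[(1S)-1-{2-methoxy-4-[3-(triisopropylsilyloxy)propyl]phenoxy}-2-(triisopropylsilyloxy)ethyl]oxolane-3,3-dicarbaldehyde | CC(C)[Si](C(C)C)(C(C)C)OC[C@H](Oc1ccc(CCCO[Si](C(C)C)(C(C)C)C(C)C)cc1OC)[C@H]1O[C@H](c2ccc(O[Si](C(C)C)(C(C)C)C(C)C)c(OC)c2)[C@@H](COCc2ccccc2)C1(C=O)C=O | intermediate
28 | (2S,4R,5S)-4-(hydroxymethyl)-5-[3-methoxy-4-(triisopropylsilyloxy)phenyl]-2-[(1S)-1-{2-methoxy-4-[3-(triisopropylsilyloxy)propyl]phenoxy}-2-(triisopropylsilyloxy)ethyl]oxolane-3,3-dicarbaldehyde | CC(C)[Si](C(C)C)(C(C)C)OC[C@H](Oc1ccc(CCCO[Si](C(C)C)(C(C)C)C(C)C)cc1OC)[C@H]1O[C@H](c2ccc(O[Si](C(C)C)(C(C)C)C(C)C)c(OC)c2)[C@@H](CO)C1(C=O)C=O | intermediate (not isolated)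
29 | (1R,2S,4S,5R)-6-hydroxy-2-[3-methoxy-4-(triisopropylsilyloxy)phenyl]-4-[(1S)-1-{2-methoxy-4-[3-(triisopropylsilyloxy)propyl]phenoxy}-2-(triisopropylsilyloxy)ethyl]-3,7-dioxabicyclo[3.3.0]octane-5-carbaldehyde (cis-fused; mixture of C6 anomers) | CC(C)[Si](C(C)C)(C(C)C)OC[C@H](Oc1ccc(CCCO[Si](C(C)C)(C(C)C)C(C)C)cc1OC)[C@H]1O[C@H](c2ccc(O[Si](C(C)C)(C(C)C)C(C)C)c(OC)c2)[C@H]2COC(O)[C@@]12C=O | intermediate
30 | (triphenylphosphoranylidene)ethenone (Bestmann ylide) | O=C=C=P(c1ccccc1)(c1ccccc1)c1ccccc1 | starting material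
31 | (triphenylphosphoranylidene)acetate ester of the C6 lactol hydroxyl of 29 | CC(C)[Si](C(C)C)(C(C)C)OC[C@H](Oc1ccc(CCCO[Si](C(C)C)(C(C)C)C(C)C)cc1OC)[C@H]1O[C@H](c2ccc(O[Si](C(C)C)(C(C)C)C(C)C)c(OC)c2)[C@H]2COC(OC(=O)C=P(c3ccccc3)(c3ccccc3)c3ccccc3)[C@@]12C=O | intermediate (not isolated)
32 | tricyclic δ-lactone acylal: the C6 lactol oxygen of the (1R,2S,4S,5R)-3,7-dioxabicyclo[3.3.0]octane of 29 is acylated by a (Z)-propenoic acid whose C3 is bonded to C5 (5,6-dihydro-2H-pyran-2-one ring C; acetal carbon as a mixture) | CC(C)[Si](C(C)C)(C(C)C)OC[C@H](Oc1ccc(CCCO[Si](C(C)C)(C(C)C)C(C)C)cc1OC)[C@H]1O[C@H](c2ccc(O[Si](C(C)C)(C(C)C)C(C)C)c(OC)c2)[C@H]2COC3OC(=O)C=C[C@]123 | intermediate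
33 | diethyl (methoxymethyl)phosphonate | COCP(=O)(OCC)OCC | starting material
34 | diethyl {(3Z)-4-[(1R,2S,4S,5R)-6-hydroxy-2-aryl-4-(side chain)-3,7-dioxabicyclo[3.3.0]octan-5-yl]-1-methoxy-2-oxobut-3-enyl}phosphonate (aryl and side chain as in 29; mixture at C6 and at the phosphonate carbon) | CC(C)[Si](C(C)C)(C(C)C)OC[C@H](Oc1ccc(CCCO[Si](C(C)C)(C(C)C)C(C)C)cc1OC)[C@H]1O[C@H](c2ccc(O[Si](C(C)C)(C(C)C)C(C)C)c(OC)c2)[C@H]2COC(O)[C@@]12/C=C\C(=O)C(OC)P(=O)(OCC)OCC | intermediate (not isolated)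
35 | (1S,3S,4R,5S)-4-(hydroxymethyl)-7-methoxy-3-[3-methoxy-4-(triisopropylsilyloxy)phenyl]-1-[(1S)-1-{2-methoxy-4-[3-(triisopropylsilyloxy)propyl]phenoxy}-2-(triisopropylsilyloxy)ethyl]-2-oxaspiro[4.5]deca-6,9-dien-8-one | COC1=C[C@]2(C=CC1=O)[C@H](CO)[C@@H](c1ccc(O[Si](C(C)C)(C(C)C)C(C)C)c(OC)c1)O[C@@H]2[C@H](CO[Si](C(C)C)(C(C)C)C(C)C)Oc1ccc(CCCO[Si](C(C)C)(C(C)C)C(C)C)cc1OC | intermediate
36 | (1S,3S,4R,5S)-3-(4-hydroxy-3-methoxyphenyl)-4-(hydroxymethyl)-1-{(1S)-2-hydroxy-1-[4-(3-hydroxypropyl)-2-methoxyphenoxy]ethyl}-7-methoxy-2-oxaspiro[4.5]deca-6,9-dien-8-one (CNP0252711.1) | COC1=C[C@]2(C=CC1=O)[C@H](CO)[C@@H](c1ccc(O)c(OC)c1)O[C@@H]2[C@H](CO)Oc1ccc(CCCO)cc1OC | target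

**Step count and risks**

Total steps: 20. Longest linear sequence: 17 steps (steps 1, 2, 4 to 7 and 10 to 20); steps 3, 8 and 9 prepare the two side fragments.

Steps most likely to fail:

Step 19 (proposed method). The phosphonate anion may add in conjugate fashion or twice. The cis geometry of C9=C10 may be lost before ring closure. The olefination of the lactol-masked aldehyde may stall with lithium as counter-ion, or the freed alkoxide may add back to C6. The fallback uses known chemistry and sets out from 32. Methoxymethyllithium (from Bu3SnCH2OMe and n-BuLi, THF, −78 °C) is added once to the lactone carbonyl and quenched cold to give the (Z)-methoxymethyl enone lactol F1. This is then closed by a base-mediated intramolecular aldol condensation (K2CO3, MeOH, rt) between C7 and the lactol-masked aldehyde C6, which dehydrates to the dienone and returns to the route at 35.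

Step 18. The ketene ylide may acylate the primary hydroxyl of the ring-opened tautomer instead of the lactol hydroxyl, and the intramolecular Wittig reaction at the hindered neopentyl aldehyde may be slow. The fallback sets out from 29. The lactol hydroxyl is esterified with bis(2,2,2-trifluoroethyl)phosphonoacetic acid (DCC, DMAP, CH2Cl2) to give the lactol phosphonoacetate F2. Ring C is then closed by an intramolecular Still–Gennari-type olefination (K2CO3, 18-crown-6, toluene), which returns to the route at 32.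

Step 12. The quinone methide may tautomerise to the styrene before it is trapped, or the ring closure may show poor facial selectivity at C3. The fallback sets out from 21. The oxidation is run with Ag2O in methanol so that the quinone methide is trapped intermolecularly as the benzylic methyl ether F3. The oxolane is then closed by acid-mediated SN1 etherification through the benzylic cation under thermodynamic control (PPTS, CH2Cl2, rt), which returns to the route at 23.

Further compounds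
F1 | step 19 | (3Z)-4-[(1R,2S,4S,5R)-6-hydroxy-2-aryl-4-(side chain)-3,7-dioxabicyclo[3.3.0]octan-5-yl]-1-methoxybut-3-en-2-one (aryl and side chain as in 29) | CC(C)[Si](C(C)C)(C(C)C)OC[C@H](Oc1ccc(CCCO[Si](C(C)C)(C(C)C)C(C)C)cc1OC)[C@H]1O[C@H](c2ccc(O[Si](C(C)C)(C(C)C)C(C)C)c(OC)c2)[C@H]2COC(O)[C@@]12/C=C\C(=O)COC
F2 | step 18 | bis(2,2,2-trifluoroethyl)phosphonoacetate ester of the C6 lactol hydroxyl of 29 | CC(C)[Si](C(C)C)(C(C)C)OC[C@H](Oc1ccc(CCCO[Si](C(C)C)(C(C)C)C(C)C)cc1OC)[C@H]1O[C@H](c2ccc(O[Si](C(C)C)(C(C)C)C(C)C)c(OC)c2)[C@H]2COC(OC(=O)CP(=O)(OCC(F)(F)F)OCC(F)(F)F)[C@@]12C=O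
F3 | step 12 | benzylic methyl ether of 21 (methoxy group on the future C3; mixture of epimers) | O=C(N1[C@H](Cc2ccccc2)COC1=O)[C@H](Oc1ccc(CCCO[Si](C(C)C)(C(C)C)C(C)C)cc1OC)[C@@H](O)C1(COC(C)(C)OC1)[C@H](COCc1ccccc1)C(OC)c1ccc(O)c(OC)c1
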